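**Plan**

- Retrosynthesis: the ten O-benzyl groups and the two galloyl C–O bonds (at O3 and O5) are cut first. Next come the O1–C2 and C2–H bonds of the pyran ring (back to an aryl ketone), then the C2–aryl(B) bond (Weinreb ketone synthesis) and the C4–C4a bond (aryl-metal opening of a glycidate).
- Forward: the A-ring aryl-metal and methyl (R)-glycidate give a 3-aryl-lactate, which is converted to the Weinreb amide silyl ether and joined to the B-ring aryllithium. This gives the acyclic 1,3-diaryl-2-silyloxypropan-1-one, and the pyran ring is closed last by reductive cycloetherification.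
- Enabling feature: C2 is an aryl ketone carbon next to the C3–O stereocentre. The A ring of the seco compound is a 2-substituted 5-benzyloxyresorcinol whose two free hydroxyls (future O1 and O5) are homotopic, so ring closure on either one leaves exactly one free phenol, at C5, while O7 stays benzylated.
- Stereochemistry: C3 (R) comes from methyl (R)-glycidate and is not touched afterwards. C2 (R) is set in the ring closure by 1,2-induction from C3, giving the 2,3-cis relationship.
- End game: one double Steglich esterification puts galloyl groups on O3 and O5, and hydrogenolysis frees all phenols.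

Key step: step 8

Assumption: keto-bisphenol 14 is drawn as the open-chain ketone, taken to be the resting form of such 3-(2-hydroxyaryl)-1-arylpropan-1-ones; any hemiketal tautomer present would enter the same oxocarbenium ion.

**Route**

Step 1
Reactants: 1 5-(benzyloxy)benzene-1,3-diol
Product: 2 1-(benzyloxy)-3,5-bis(methoxymethoxy)benzene
Conditions: NaH (2.4 equiv), MOMCl (2.4 equiv), DMF, 0 °C → rt
Reagents that add atoms: chloromethyl methyl ether (MOMCl), COCCl
Why: Williamson-type O-alkylation of both phenoxides should give the bis-MOM ether, whose two acetal groups later direct metalation to the carbon between them.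

Step 2
Reactants: 2 1-(benzyloxy)-3,5-bis(methoxymethoxy)benzene; 3 methyl (R)-glycidate (methyl (2R)-oxirane-2-carboxylate)
Product: 6 methyl (R)-3-[4-(benzyloxy)-2,6-bis(methoxymethoxy)phenyl]-2-hydroxypropanoate, via aryllithium 4 (not isolated), via arylmagnesium bromide 5 (not isolated)
Conditions: 2 (1.3 equiv), n-BuLi, THF, 0 °C; MgBr2·OEt2, 0 °C; CuI (10 mol %), then 3, −40 → −20 °C; then H2O
Reagents that add atoms: none
Why: Directed ortho-metalation should occur at the position flanked by both OMOM groups, and the copper-catalysed epoxide opening by the aryl Grignard attacks the unsubstituted C3 of the glycidate (SN2), so the stereocentre of 3 is not involved and becomes C3 of the flavan with R configuration.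

Step 3
Reactants: 6 methyl (R)-3-[4-(benzyloxy)-2,6-bis(methoxymethoxy)phenyl]-2-hydroxypropanoate
Product: 7 (R)-3-[4-(benzyloxy)-2,6-bis(methoxymethoxy)phenyl]-2-hydroxy-N-methoxy-N-methylpropanamide
Conditions: MeNH(OMe)·HCl (3 equiv), i-PrMgCl (6.5 equiv), THF, −20 → 0 °C; then aq NH4Cl
Reagents that add atoms: N,O-dimethylhydroxylamine hydrochloride, CNOC.Cl
Why: Weinreb amide formation by aminolysis of the ester with the chloromagnesium amide should proceed with the free alcohol carried as its magnesium alkoxide and without touching the α-stereocentre.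

Step 4
Reactants: 7 (R)-3-[4-(benzyloxy)-2,6-bis(methoxymethoxy)phenyl]-2-hydroxy-N-methoxy-N-methylpropanamide
Product: 8 (R)-3-[4-(benzyloxy)-2,6-bis(methoxymethoxy)phenyl]-2-[(tert-butyldiphenylsilyl)oxy]-N-methoxy-N-methylpropanamide
Conditions: TBDPSCl (1.3 equiv), imidazole (3 equiv), DMAP (cat.), DMF, rt → 40 °C
Reagents that add atoms: tert-butyl(chloro)diphenylsilane (TBDPSCl), CC(C)(C)[Si](Cl)(c1ccccc1)c1ccccc1
Why: Imidazole-mediated silylation of the secondary alcohol installs a bulky, non-chelating silyl ether that should survive the aryllithium addition, the acetal cleavage and the Lewis acid of the ring closure.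

Step 5
Reactants: 9 5-bromobenzene-1,2,3-triol
Product: 10 5-bromo-1,2,3-tris(benzyloxy)benzene
Conditions: BnBr (3.3 equiv), K2CO3 (3.5 equiv), DMF, rt, under argon
Reagents that add atoms: benzyl bromide, BrCc1ccccc1
Why: Williamson ether synthesis on the three phenols should give the tribenzyl ether, with air excluded to protect the pyrogallol.

Step 6
Reactants: 10 5-bromo-1,2,3-tris(benzyloxy)benzene; 8 (R)-3-[4-(benzyloxy)-2,6-bis(methoxymethoxy)phenyl]-2-[(tert-butyldiphenylsilyl)oxy]-N-methoxy-N-methylpropanamide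
Product: 12 (R)-3-[4-(benzyloxy)-2,6-bis(methoxymethoxy)phenyl]-2-[(tert-butyldiphenylsilyl)oxy]-1-[3,4,5-tris(benzyloxy)phenyl]propan-1-one, via aryllithium 11 (not isolated)
Conditions: 10 (1.5 equiv), n-BuLi (1.45 equiv), THF, −78 °C; then 8, −78 → −40 °C; then H2O
Reagents that add atoms: none
Why: Bromine–lithium exchange followed by Weinreb ketone synthesis should stop at the ketone because the chelated tetrahedral adduct persists until the quench, which also keeps the α-silyloxy stereocentre from enolising.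

Step 7
Reactants: 12 (R)-3-[4-(benzyloxy)-2,6-bis(methoxymethoxy)phenyl]-2-[(tert-butyldiphenylsilyl)oxy]-1-[3,4,5-tris(benzyloxy)phenyl]propan-1-one
Product: 14 (R)-3-[4-(benzyloxy)-2,6-dihydroxyphenyl]-2-[(tert-butyldiphenylsilyl)oxy]-1-[3,4,5-tris(benzyloxy)phenyl]propan-1-one, via bis(bromomethyl) ether 13 (not isolated)
Conditions: Me2BBr (4 equiv), CH2Cl2, −78 → −50 °C; then THF/sat. aq NaHCO3, 0 °C
Reagents that add atoms: none
Why: Low-temperature Lewis acid cleavage of the acetal (MOM) ethers by a dialkylboron bromide should give bromomethyl ethers that hydrolyse on the basic work-up, leaving benzyl ethers, the TBDPS ether and the ketone untouched and exposing the α-silyloxy ketone to no protic acid.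

Step 8
Reactants: 14 (R)-3-[4-(benzyloxy)-2,6-dihydroxyphenyl]-2-[(tert-butyldiphenylsilyl)oxy]-1-[3,4,5-tris(benzyloxy)phenyl]propan-1-one
Product: 16 (2R,3R)-7-(benzyloxy)-3-[(tert-butyldiphenylsilyl)oxy]-2-[3,4,5-tris(benzyloxy)phenyl]chroman-5-ol, via oxocarbenium triflate 15 (not isolated)
Conditions: Et3SiH (6 equiv), TMSOTf (0.5 equiv), CH2Cl2, −78 → −30 °C; then Et3N, MeOH; aq NaHCO3
Reagents that add atoms: none
Why: TMSOTf activates the aryl ketone, one of the two phenols adds to the carbonyl carbon, and ionisation of the resulting silylated adduct gives the cyclic 2-aryl oxocarbenium ion 15, which Et3SiH reduces irreversibly; the closest known reaction type is the Lewis acid/silane reductive etherification of hydroxy ketones, as used for 2-arylchromans and 1-C-aryl glycosides. The only ring closed is the pyran ring, by 6-exo-trig addition of the phenol oxygen to the C2 carbonyl (O1–C2 bond) followed by hydride capture at C2. The new stereocentre C2 is controlled by the existing C3 centre: in the half-chair cation the C3–OTBDPS group should lie pseudoaxial to avoid A(1,2) strain with the coplanar, conjugated B ring, and hydride should enter along the axial trajectory anti to it, which places the aryl group cis to the C3 oxygen, i.e. (2R,3R). Site selectivity between O1 and O5 does not arise, because the two hydroxyls of the 2-substituted 5-benzyloxyresorcinol are exchanged by rotation about the C4–C4a bond, so either closure gives 16 and leaves the single free phenol at C5. The step needs reduction of the cation to outrun both loss of the C3 proton (which would give the 4H-chromene enol ether and scramble C3) and direct ionic hydrogenation of the open-chain ketone; the large excess of silane, the low temperature and the intramolecular phenol addition should secure this.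

Step 9
Reactants: 16 (2R,3R)-7-(benzyloxy)-3-[(tert-butyldiphenylsilyl)oxy]-2-[3,4,5-tris(benzyloxy)phenyl]chroman-5-ol
Product: 17 (2R,3R)-7-(benzyloxy)-2-[3,4,5-tris(benzyloxy)phenyl]chromane-3,5-diol
Conditions: TBAF (1.5 equiv), AcOH (1.5 equiv), THF, 0 °C → rt
Reagents that add atoms: none
Why: Fluoride-mediated desilylation should cleave only the Si–O bond, and the acetic acid buffer keeps the C5 phenol from becoming a free phenoxide that could open the pyran ring and epimerise C2.

Step 10
Reactants: 17 (2R,3R)-7-(benzyloxy)-2-[3,4,5-tris(benzyloxy)phenyl]chromane-3,5-diol; 18 3,4,5-tris(benzyloxy)benzoic acid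
Product: 19 (2R,3R)-7-(benzyloxy)-2-[3,4,5-tris(benzyloxy)phenyl]chromane-3,5-diyl bis[3,4,5-tris(benzyloxy)benzoate]
Conditions: 18 (2.6 equiv), DCC (2.8 equiv), DMAP (0.5 equiv), CH2Cl2, 0 °C → rt
Reagents that add atoms: none
Why: Steglich esterification should acylate the C3 alcohol and the C5 phenol, the only free hydroxyls, in one operation, because O7 and all other phenols are benzyl ethers, and no stereocentre is touched.

Step 11
Reactants: 19 (2R,3R)-7-(benzyloxy)-2-[3,4,5-tris(benzyloxy)phenyl]chromane-3,5-diyl bis[3,4,5-tris(benzyloxy)benzoate]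
Product: 20 epigallocatechin 3,5-digallate, (2R,3R)-7-hydroxy-2-(3,4,5-trihydroxyphenyl)chromane-3,5-diyl bis(3,4,5-trihydroxybenzoate)
Conditions: H2 (1 atm), 20% Pd(OH)2/C, THF/MeOH (4:1), rt
Reagents that add atoms: none
Why: Catalytic hydrogenolysis of all ten O-benzyl groups under neutral conditions should leave both gallate esters, the pyran ring and both stereocentres intact and give the target.

**Compound list**

1 | 5-(benzyloxy)benzene-1,3-diol | Oc1cc(O)cc(OCc2ccccc2)c1 | starting material
2 | 1-(benzyloxy)-3,5-bis(methoxymethoxy)benzene | COCOc1cc(OCOC)cc(OCc2ccccc2)c1 | intermediate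
3 | methyl (R)-glycidate | COC(=O)[C@H]1CO1 | starting material
4 | [4-(benzyloxy)-2,6-bis(methoxymethoxy)phenyl]lithium | [Li]c1c(OCOC)cc(OCc2ccccc2)cc1OCOC | intermediate
5 | [4-(benzyloxy)-2,6-bis(methoxymethoxy)phenyl]magnesium bromide | Br[Mg]c1c(OCOC)cc(OCc2ccccc2)cc1OCOC | intermediate
6 | methyl (R)-3-[4-(benzyloxy)-2,6-bis(methoxymethoxy)phenyl]-2-hydroxypropanoate | COC(=O)[C@H](O)Cc1c(OCOC)cc(OCc2ccccc2)cc1OCOC | intermediate
7 | (R)-3-[4-(benzyloxy)-2,6-bis(methoxymethoxy)phenyl]-2-hydroxy-N-methoxy-N-methylpropanamide | CON(C)C(=O)[C@H](O)Cc1c(OCOC)cc(OCc2ccccc2)cc1OCOC | intermediate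
8 | (R)-3-[4-(benzyloxy)-2,6-bis(methoxymethoxy)phenyl]-2-[(tert-butyldiphenylsilyl)oxy]-N-methoxy-N-methylpropanamide | CON(C)C(=O)[C@H](O[Si](c1ccccc1)(c1ccccc1)C(C)(C)C)Cc1c(OCOC)cc(OCc2ccccc2)cc1OCOC | intermediate
9 | 5-bromobenzene-1,2,3-triol | Oc1cc(Br)cc(O)c1O | starting material
10 | 5-bromo-1,2,3-tris(benzyloxy)benzene | Brc1cc(OCc2ccccc2)c(OCc2ccccc2)c(OCc2ccccc2)c1 | intermediate
11 | [3,4,5-tris(benzyloxy)phenyl]lithium | [Li]c1cc(OCc2ccccc2)c(OCc2ccccc2)c(OCc2ccccc2)c1 | intermediate
12 | (R)-3-[4-(benzyloxy)-2,6-bis(methoxymethoxy)phenyl]-2-[(tert-butyldiphenylsilyl)oxy]-1-[3,4,5-tris(benzyloxy)phenyl]propan-1-one | O=C(c1cc(OCc2ccccc2)c(OCc2ccccc2)c(OCc2ccccc2)c1)[C@H](O[Si](c1ccccc1)(c1ccccc1)C(C)(C)C)Cc1c(OCOC)cc(OCc2ccccc2)cc1OCOC | intermediate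
13 | (R)-3-[4-(benzyloxy)-2,6-bis(bromomethoxy)phenyl]-2-[(tert-butyldiphenylsilyl)oxy]-1-[3,4,5-tris(benzyloxy)phenyl]propan-1-one | O=C(c1cc(OCc2ccccc2)c(OCc2ccccc2)c(OCc2ccccc2)c1)[C@H](O[Si](c1ccccc1)(c1ccccc1)C(C)(C)C)Cc1c(OCBr)cc(OCc2ccccc2)cc1OCBr | intermediate
14 | (R)-3-[4-(benzyloxy)-2,6-dihydroxyphenyl]-2-[(tert-butyldiphenylsilyl)oxy]-1-[3,4,5-tris(benzyloxy)phenyl]propan-1-one | O=C(c1cc(OCc2ccccc2)c(OCc2ccccc2)c(OCc2ccccc2)c1)[C@H](O[Si](c1ccccc1)(c1ccccc1)C(C)(C)C)Cc1c(O)cc(OCc2ccccc2)cc1O | intermediate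
15 | (3R)-7-(benzyloxy)-3-[(tert-butyldiphenylsilyl)oxy]-5-hydroxy-2-[3,4,5-tris(benzyloxy)phenyl]-3,4-dihydrochromenylium triflate | CC(C)(C)[Si](c1ccccc1)(c1ccccc1)O[C@@H]1Cc2c(O)cc(OCc3ccccc3)cc2[O+]=C1c1cc(OCc3ccccc3)c(OCc3ccccc3)c(OCc3ccccc3)c1.[O-]S(=O)(=O)C(F)(F)F | intermediate
16 | (2R,3R)-7-(benzyloxy)-3-[(tert-butyldiphenylsilyl)oxy]-2-[3,4,5-tris(benzyloxy)phenyl]chroman-5-ol | Oc1cc(OCc3ccccc3)cc2c1C[C@@H](O[Si](c1ccccc1)(c1ccccc1)C(C)(C)C)[C@@H](c1cc(OCc3ccccc3)c(OCc3ccccc3)c(OCc3ccccc3)c1)O2 | intermediate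
17 | (2R,3R)-7-(benzyloxy)-2-[3,4,5-tris(benzyloxy)phenyl]chromane-3,5-diol | Oc1cc(OCc3ccccc3)cc2c1C[C@@H](O)[C@@H](c1cc(OCc3ccccc3)c(OCc3ccccc3)c(OCc3ccccc3)c1)O2 | intermediate
18 | 3,4,5-tris(benzyloxy)benzoic acid | OC(=O)c1cc(OCc2ccccc2)c(OCc2ccccc2)c(OCc2ccccc2)c1 | starting material
19 | (2R,3R)-7-(benzyloxy)-2-[3,4,5-tris(benzyloxy)phenyl]chromane-3,5-diyl bis[3,4,5-tris(benzyloxy)benzoate] | O=C(Oc1cc(OCc3ccccc3)cc2c1C[C@@H](OC(=O)c1cc(OCc3ccccc3)c(OCc3ccccc3)c(OCc3ccccc3)c1)[C@@H](c1cc(OCc3ccccc3)c(OCc3ccccc3)c(OCc3ccccc3)c1)O2)c1cc(OCc2ccccc2)c(OCc2ccccc2)c(OCc2ccccc2)c1 | intermediate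
20 | epigallocatechin 3,5-digallate | O=C(Oc1cc(O)cc2c1C[C@@H](OC(=O)c1cc(O)c(O)c(O)c1)[C@@H](c1cc(O)c(O)c(O)c1)O2)c1cc(O)c(O)c(O)c1 | target

**Summary and fallbacks**

Total step count: 11. Longest linear sequence: 10 steps (steps 1–4 and 6–11; step 5 is a one-step side branch).

Steps most likely to fail:

1. Step 8. Hydride delivery to the cyclic cation may show insufficient facial selectivity, the cation may lose its C3 proton before it is reduced (eroding the C3 configuration), or the open-chain ketone may be reduced directly. The fallback sets out from 14 and returns at 16. Reagent-controlled asymmetric transfer hydrogenation of the aryl ketone (Noyori-type, RuCl[(R,R)-TsDPEN](p-cymene), HCO2H/Et3N) should give (1S,2R)-3-[4-(benzyloxy)-2,6-dihydroxyphenyl]-2-[(tert-butyldiphenylsilyl)oxy]-1-[3,4,5-tris(benzyloxy)phenyl]propan-1-ol F1; here the catalyst has to override the Felkin–Anh preference of the α-silyloxy ketone. An intramolecular Mitsunobu etherification (PPh3, DIAD, THF, 0 °C) should then form the O1–C2 bond by SN2 displacement with inversion at the benzylic carbon, giving 16 without a cation at C2.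

2. Step 2. The aryl-metal may attack the ester carbonyl of the glycidate, open the epoxide at C2 instead of C3, or the benzyl ether may be metalated at its CH2 group. The fallback sets out from 2 and returns at 6, with the stereocentre set by a catalyst instead of the chiral pool. Aryllithium 4 is formylated with DMF to 4-(benzyloxy)-2,6-bis(methoxymethoxy)benzaldehyde F2. Horner–Wadsworth–Emmons olefination with methyl 2-acetoxy-2-(dimethoxyphosphoryl)acetate (LiCl, DBU, MeCN) should give methyl (Z)-2-acetoxy-3-[4-(benzyloxy)-2,6-bis(methoxymethoxy)phenyl]prop-2-enoate F3. Rhodium-catalysed asymmetric hydrogenation with the (R,R)-Et-DuPhos ligand (the enantiomer expected to give (R)-2-acyloxy esters; H2, MeOH) should give methyl (R)-2-acetoxy-3-[4-(benzyloxy)-2,6-bis(methoxymethoxy)phenyl]propanoate F4, and K2CO3/MeOH removes the acetate to give 6.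

3. Step 7. Acetal cleavage may be incomplete or unselective (attack on benzyl ethers or the silyl ether), or the freed keto-phenol may cyclise and dehydrate before it is isolated. The fallback sets out from 12 and returns at 16, by-passing 14. Exchange of the aryl MOM ethers for trimethylsilyl ethers (TMSOTf, 2,2′-bipyridyl, CH2Cl2, 0 °C) should give (R)-3-[4-(benzyloxy)-2,6-bis(trimethylsilyloxy)phenyl]-2-[(tert-butyldiphenylsilyl)oxy]-1-[3,4,5-tris(benzyloxy)phenyl]propan-1-one F5. This is not hydrolysed but treated in the same flask with Et3SiH and further TMSOTf at −78 °C, so that an aryl silyl ether instead of a free phenol adds to the ketone (reductive etherification of a silyl ether); aqueous work-up cleaves the remaining aryl O–Si bond and delivers 16.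

Further compounds
F1 | step 8 | (1S,2R)-3-[4-(benzyloxy)-2,6-dihydroxyphenyl]-2-[(tert-butyldiphenylsilyl)oxy]-1-[3,4,5-tris(benzyloxy)phenyl]propan-1-ol | O[C@@H](c1cc(OCc2ccccc2)c(OCc2ccccc2)c(OCc2ccccc2)c1)[C@H](O[Si](c1ccccc1)(c1ccccc1)C(C)(C)C)Cc1c(O)cc(OCc2ccccc2)cc1O
F2 | step 2 | 4-(benzyloxy)-2,6-bis(methoxymethoxy)benzaldehyde | O=Cc1c(OCOC)cc(OCc2ccccc2)cc1OCOC
F3 | step 2 | methyl (Z)-2-acetoxy-3-[4-(benzyloxy)-2,6-bis(methoxymethoxy)phenyl]prop-2-enoate | COC(=O)/C(OC(C)=O)=C/c1c(OCOC)cc(OCc2ccccc2)cc1OCOC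
F4 | step 2 | methyl (R)-2-acetoxy-3-[4-(benzyloxy)-2,6-bis(methoxymethoxy)phenyl]propanoate | COC(=O)[C@H](OC(C)=O)Cc1c(OCOC)cc(OCc2ccccc2)cc1OCOC
F5 | step 7 | (R)-3-[4-(benzyloxy)-2,6-bis(trimethylsilyloxy)phenyl]-2-[(tert-butyldiphenylsilyl)oxy]-1-[3,4,5-tris(benzyloxy)phenyl]propan-1-one | O=C(c1cc(OCc2ccccc2)c(OCc2ccccc2)c(OCc2ccccc2)c1)[C@H](O[Si](c1ccccc1)(c1ccccc1)C(C)(C)C)Cc1c(O[Si](C)(C)C)cc(OCc2ccccc2)cc1O[Si](C)(C)C
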